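## Retrosynthetic overview
1. The lactol ring comes from a 5-alkyl-2,3-dihydro-4H-pyran-4-one by 1,2-reduction and then mild aqueous acid (Stork–Danheiser/Ferrier-type transposition). The ring enforces the Z-olefin.
2. The C16 side chain is attached by B-alkyl Suzuki coupling of the α-iodo-dihydropyranone with homofarnesyl-9-BBN, made from (E,E)-farnesol.
3. The dihydropyranone comes from 6-endo closure of a β-hydroxy ynone (via its enaminone), built from an aldehyde and ethynyl Grignard.
4. The hydroxyalkyl-succinimide comes from O→N acyl transfer in a trans-paraconamide. The trans relationship is set by thermodynamic epimerisation in the γ-lactone.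
5. The carbinol comes from ketoreductase reduction of an achiral β-keto ester. Ring order: γ-lactone (temporary), then succinimide, then dihydropyranone, then dihydropyranol.

Assumption: the lactol carbon is configurationally labile through ring–chain tautomerism. The drawn 6S (2,6-cis) epimer is therefore obtained by equilibration and separation, not by a stereoselective bond formation.

## Route

**Step 1**
Reactants: 1, 3-(benzyloxy)propanoic acid; 2, mono-tert-butyl malonate
Product: 3, tert-butyl 5-(benzyloxy)-3-oxopentanoate (achiral)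
Conditions: 1, CDI, THF, rt; then 2, MgCl2, Et3N, MeCN, rt → 40 °C; 10% citric acid
Reagents that add atoms: mono-tert-butyl malonate (2), CC(C)(C)OC(=O)CC(=O)O (delivers CH2CO2tBu, loses CO2)
Why: In this Masamune–Brooks decarboxylative Claisen condensation the acyl imidazolide is C-acylated by the magnesium malonate enolate under near-neutral conditions, so the β-benzyloxy group is not eliminated and no stereocentre forms.

**Step 2**
Reactants: 3
Product: 4, tert-butyl (3R)-5-(benzyloxy)-3-hydroxypentanoate
Conditions: ketoreductase (KRED, NADPH-dependent oxidoreductase, EC 1.1.1; (R)-selective member of a screening panel), NADP+ (cat.), i-PrOH (15% v/v), K-phosphate pH 7.0, 30 °C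
Reagents that add atoms: none
Why: β-Keto esters are a benchmark substrate class for enzymatic asymmetric ketone reduction, and hydride delivery to one face of the prochiral ketone (≥99% ee expected) creates the first stereocentre, (R), which becomes the ring C–O carbon.

**Step 3**
Reactants: 4; 5, allyl bromide
Product: 6, tert-butyl (2R)-2-[(1R)-3-(benzyloxy)-1-hydroxypropyl]pent-4-enoate (2,3-anti)
Conditions: LDA (2.2 equiv), THF, −78 → −20 °C; 5 (2 equiv), DMPU, −78 → −20 °C
Reagents that add atoms: allyl bromide (5), C=CCBr
Why: In the Fráter–Seebach alkylation the lithium-chelated dianion is allylated anti to the side chain (dr ≥95:5), which installs the masked CH2CO2H arm and leaves an α-centre that is corrected in step 6.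

**Step 4**
Reactants: 6
Product: 7, tert-butyl (2R,3R)-2-[2-(benzyloxy)ethyl]-5-hydroxytetrahydrofuran-3-carboxylate (lactol, anomer mixture)
Conditions: O3, CH2Cl2, −78 °C; PPh3, → rt
Reagents that add atoms: ozone, [O-][O+]=O
Why: Ozonolysis cleaves the only alkene and the neighbouring hydroxyl captures the aldehyde as a γ-lactol, with neither existing stereocentre touched.

**Step 5**
Reactants: 7
Product: 8, tert-butyl (2R,3R)-2-[2-(benzyloxy)ethyl]-5-oxotetrahydrofuran-3-carboxylate (cis-paraconate)
Conditions: TEMPO (10 mol %), PhI(OAc)2, CH2Cl2, rt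
Reagents that add atoms: none
Why: TEMPO/PhI(OAc)2 oxidation of a lactol to a lactone is mild and leaves the benzyl ether and tert-butyl ester intact.

**Step 6**
Reactants: 8
Product: 9, tert-butyl (2R,3S)-2-[2-(benzyloxy)ethyl]-5-oxotetrahydrofuran-3-carboxylate (trans-paraconate)
Conditions: DBU (0.3 equiv), toluene, rt → 40 °C; chromatography, cis isomer recycled
Reagents that add atoms: none
Why: Thermodynamic epimerisation through the ester enolate affects only the carbon α to the ester, reprotonation outruns E1cB lactone opening with a catalytic amidine, and the trans lactone is favoured (about ≥9:1), which sets the future succinimide centre as (S).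

**Step 7**
Reactants: 9
Product: 10, (2R,3S)-2-[2-(benzyloxy)ethyl]-5-oxotetrahydrofuran-3-carboxylic acid
Conditions: TFA/CH2Cl2 1:3, 0 °C → rt
Reagents that add atoms: none
Why: Acidolysis of the tert-butyl ester (loss of isobutene) spares the lactone and benzyl ether and uses no base, so no epimerisation occurs.

**Step 8**
Reactants: 10
Product: 11, (2R,3S)-2-[2-(benzyloxy)ethyl]-5-oxotetrahydrofuran-3-carboxamide
Conditions: i-BuOCOCl, NMM, THF, −15 °C; NH3 (0.5 M in dioxane), −15 → 0 °C
Reagents that add atoms: ammonia, N
Why: In this mixed-anhydride amidation the anhydride reacts with ammonia far faster than the lactone at low temperature, and the trans arrangement is also the stable one.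

**Step 9**
Reactants: 11
Product: 12, (3S)-3-[(1R)-3-(benzyloxy)-1-hydroxypropyl]pyrrolidine-2,5-dione
Conditions: NaOMe (1.1 equiv), MeOH, 0 °C → rt; AcOH (1.1 equiv), 0 °C; used promptly
Reagents that add atoms: none
Why: Intramolecular O→N acyl transfer (methoxide opens the lactone, then amide–ester imide closure) is driven by irreversible deprotonation of the imide (pKa about 9.6), and no bond to either stereocentre is broken because N–H deprotonation precedes any C–H deprotonation.

**Step 10**
Reactants: 12
Product: 13, (3S)-3-[(1R)-3-(benzyloxy)-1-(tert-butyldimethylsilyloxy)propyl]pyrrolidine-2,5-dione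
Conditions: TBSOTf (2.5 equiv), 2,6-lutidine, CH2Cl2, −20 → 0 °C; MeOH/aq NaHCO3 work-up
Reagents that add atoms: TBSOTf, CC(C)(C)[Si](C)(C)OS(=O)(=O)C(F)(F)F
Why: Fast O-silylation caps the carbinol so it cannot re-attack the imide, and any N-silyl group is hydrolysed on work-up.

**Step 11**
Reactants: 13
Product: 14, (3S)-3-[(1R)-1-(tert-butyldimethylsilyloxy)-3-hydroxypropyl]pyrrolidine-2,5-dione
Conditions: H2 (1 atm), 10% Pd/C, EtOAc, rt
Reagents that add atoms: none
Why: Neutral hydrogenolysis of the benzyl ether is carried out while the molecule still contains no alkene, and the TBS ether and imide are inert.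

**Step 12**
Reactants: 14
Product: 15, (3R)-3-(tert-butyldimethylsilyloxy)-3-[(3S)-2,5-dioxopyrrolidin-3-yl]propanal
Conditions: DMP, NaHCO3, CH2Cl2, 0 °C → rt
Reagents that add atoms: none
Why: Buffered Dess–Martin oxidation gives the β-silyloxy aldehyde without elimination and tolerates the N–H imide.

**Step 13**
Reactants: 15; 16, ethynylmagnesium bromide
Product: 17, (3S)-3-[(1R)-1-(tert-butyldimethylsilyloxy)-3-hydroxypent-4-yn-1-yl]pyrrolidine-2,5-dione (carbinol epimers, inconsequential)
Conditions: 16 (3.0 equiv), THF, −78 → −30 °C; cold sat. NH4Cl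
Reagents that add atoms: ethynylmagnesium bromide (16), C#C[Mg]Br
Why: In this Grignard 1,2-addition the first equivalent converts the imide into its unreactive magnesium imidate, the weakly basic acetylide then adds only to the aldehyde, and the cold quench prevents silyl migration.

**Step 14**
Reactants: 17
Product: 18, (3S)-3-[(1R)-1-(tert-butyldimethylsilyloxy)-3-oxopent-4-yn-1-yl]pyrrolidine-2,5-dione
Conditions: DMP, NaHCO3, CH2Cl2, 0 °C; used crude
Reagents that add atoms: none
Why: Dess–Martin oxidation of the propargylic alcohol removes the undefined carbinol centre and gives the terminal ynone under non-basic conditions.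

**Step 15**
Reactants: 18
Product: 19, (3S)-3-[(2R)-4-oxo-3,4-dihydro-2H-pyran-2-yl]pyrrolidine-2,5-dione
Conditions: Et2NH (2 equiv), MeCN, 0 °C, 15 min (enaminone, not isolated); then 48% aq HF, 0 °C → rt
Reagents that add atoms: none (Et2NH adds and is expelled again)
Why: Aza-Michael addition tames the ynone as an enaminone, and acid then removes the TBS group so the freed hydroxyl closes by 6-endo addition–elimination faster than it can attack the imide, with the C–O stereocentre retained.

**Step 16**
Reactants: 19
Product: 20, (3S)-3-[(2R)-5-iodo-4-oxo-3,4-dihydro-2H-pyran-2-yl]pyrrolidine-2,5-dione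
Conditions: I2 (2 equiv), pyridine/CH2Cl2 1:1, rt, dark; aq Na2S2O3
Reagents that add atoms: iodine, II
Why: Johnson-type α-iodination occurs at the nucleophilic α-carbon of the vinylogous ester, and any N-iodination of the imide is reversible.

**Step 17**
Reactants: 21, (2E,6E)-farnesol
Product: 22, (2E,6E)-farnesal
Conditions: activated MnO2, CH2Cl2, rt
Reagents that add atoms: none
Why: MnO2 allylic oxidation gives the enal with the olefin geometry retained.

**Step 18**
Reactants: 22; 23, methyltriphenylphosphonium bromide
Product: 24, (3E,7E)-4,8,12-trimethyltrideca-1,3,7,11-tetraene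
Conditions: 23, n-BuLi, THF, 0 °C; then 22, 0 °C → rt
Reagents that add atoms: methyltriphenylphosphonium bromide (23), C[P+](c1ccccc1)(c1ccccc1)c1ccccc1.[Br-]
Why: Wittig methylenation of the enal adds the sixteenth carbon and does not disturb the trisubstituted E-olefins.

**Step 19**
Reactants: 24; 25, 9-BBN
Product: 26, 9-[(3E,7E)-4,8,12-trimethyltrideca-3,7,11-trien-1-yl]-9-borabicyclo[3.3.1]nonane
Conditions: 25 (0.95 equiv), THF, 0 °C → rt; used as solution
Reagents that add atoms: 9-BBN (25), B1C2CCCC1CCC2
Why: Anti-Markovnikov hydroboration by the bulky borane attacks only the monosubstituted terminus of the diene, and using it sub-stoichiometrically leaves no B–H to reduce the enone in step 20.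

**Step 20**
Reactants: 20; 26
Product: 27, (3S)-3-[(2R)-4-oxo-5-[(3E,7E)-4,8,12-trimethyltrideca-3,7,11-trien-1-yl]-3,4-dihydro-2H-pyran-2-yl]pyrrolidine-2,5-dione
Conditions: 26 (1.5 equiv), PdCl2(dppf)·CH2Cl2 (5 mol %), AsPh3 (10 mol %), Cs2CO3 (3 equiv), DMF/THF/H2O, rt; no peroxide work-up
Reagents that add atoms: borane 26, CC(C)=CCC/C(C)=C/CC/C(C)=C/CCB1C2CCCC1CCC2 (transfers the C16 alkyl group)
Why: α-Iodoenones are excellent partners for B-alkyl Suzuki–Miyaura coupling at room temperature, and the imide sits as its anion, which resists both hydrolysis and α-epimerisation.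

**Step 21**
Reactants: 27
Product: 28, (3S)-3-[(2R)-4-hydroxy-5-[(3E,7E)-4,8,12-trimethyltrideca-3,7,11-trien-1-yl]-3,4-dihydro-2H-pyran-2-yl]pyrrolidine-2,5-dione (mainly 2,4-cis; this centre is lost in step 22)
Conditions: NaBH4, CeCl3·7H2O, MeOH, −78 → −40 °C; acetone, pH 7 buffer
Reagents that add atoms: none
Why: Luche 1,2-reduction of the enone is complete within minutes at low temperature, under which conditions an N–H succinimide is not reduced.

**Step 22**
Reactants: 28
Product: 29, (3S)-3-[(2R,6S)-6-hydroxy-5-[(3E,7E)-4,8,12-trimethyltrideca-3,7,11-trien-1-yl]-3,6-dihydro-2H-pyran-2-yl]pyrrolidine-2,5-dione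
Conditions: PPTS (0.2 equiv), THF/H2O 4:1, 0 °C → rt; lactol epimers separated (HPLC), the other epimer re-equilibrated and recycled
Reagents that add atoms: water, O
Why: In this Stork–Danheiser/Ferrier-type allylic transposition the enol-ether allylic alcohol ionises to a ring oxocarbenium ion that water captures at the acetal carbon, so the ring fixes the olefin position and Z-geometry while the lactol centre is set by equilibration.

## Compound list
1 | 3-(benzyloxy)propanoic acid | OC(=O)CCOCc1ccccc1 | starting material
2 | mono-tert-butyl malonate | CC(C)(C)OC(=O)CC(=O)O | starting material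
3 | tert-butyl 5-(benzyloxy)-3-oxopentanoate | CC(C)(C)OC(=O)CC(=O)CCOCc1ccccc1 | intermediate
4 | tert-butyl (3R)-5-(benzyloxy)-3-hydroxypentanoate | CC(C)(C)OC(=O)C[C@H](O)CCOCc1ccccc1 | intermediate
5 | allyl bromide | C=CCBr | starting material
6 | tert-butyl (2R)-2-[(1R)-3-(benzyloxy)-1-hydroxypropyl]pent-4-enoate | CC(C)(C)OC(=O)[C@H](CC=C)[C@H](O)CCOCc1ccccc1 | intermediate
7 | (2R,3R)-γ-lactol, anomer mixture | OC1C[C@@H](C(=O)OC(C)(C)C)[C@@H](CCOCc2ccccc2)O1 | intermediate
8 | cis-(2R,3R)-paraconate tert-butyl ester | O=C1C[C@@H](C(=O)OC(C)(C)C)[C@@H](CCOCc2ccccc2)O1 | intermediate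
9 | trans-(2R,3S)-paraconate tert-butyl ester | O=C1C[C@H](C(=O)OC(C)(C)C)[C@@H](CCOCc2ccccc2)O1 | intermediate
10 | trans-(2R,3S)-paraconic acid | O=C1C[C@H](C(=O)O)[C@@H](CCOCc2ccccc2)O1 | intermediate
11 | trans-(2R,3S)-paraconamide | O=C1C[C@H](C(N)=O)[C@@H](CCOCc2ccccc2)O1 | intermediate
12 | (3S)-3-[(1R)-3-(benzyloxy)-1-hydroxypropyl]succinimide | c1ccccc1COCC[C@H]([C@@H]2CC(=O)NC2=O)O | intermediate
13 | O-TBS ether of 12 | c1ccccc1COCC[C@H]([C@@H]2CC(=O)NC2=O)O[Si](C)(C)C(C)(C)C | intermediate
14 | primary alcohol | OCC[C@H]([C@@H]1CC(=O)NC1=O)O[Si](C)(C)C(C)(C)C | intermediate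
15 | aldehyde | O=CC[C@H]([C@@H]1CC(=O)NC1=O)O[Si](C)(C)C(C)(C)C | intermediate
16 | ethynylmagnesium bromide | C#C[Mg]Br | starting material
17 | propargylic alcohol (epimers) | C#CC(O)C[C@H]([C@@H]1CC(=O)NC1=O)O[Si](C)(C)C(C)(C)C | intermediate
18 | ynone | C#CC(=O)C[C@H]([C@@H]1CC(=O)NC1=O)O[Si](C)(C)C(C)(C)C | intermediate
19 | (2R)-dihydropyranone-(3S)-succinimide | O=C1C[C@H]([C@@H]2CC(=O)NC2=O)OC=C1 | intermediate
20 | 5-iodo-dihydropyranone | O=C1C[C@H]([C@@H]2CC(=O)NC2=O)OC=C1I | intermediate
21 | (2E,6E)-farnesol | CC(C)=CCC/C(C)=C/CC/C(C)=C/CO | starting material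
22 | (2E,6E)-farnesal | CC(C)=CCC/C(C)=C/CC/C(C)=C/C=O | intermediate
23 | methyltriphenylphosphonium bromide | C[P+](c1ccccc1)(c1ccccc1)c1ccccc1.[Br-] | starting material
24 | (3E,7E)-4,8,12-trimethyltrideca-1,3,7,11-tetraene | CC(C)=CCC/C(C)=C/CC/C(C)=C/C=C | intermediate
25 | 9-BBN | B1C2CCCC1CCC2 | starting material
26 | B-homofarnesyl-9-BBN | CC(C)=CCC/C(C)=C/CC/C(C)=C/CCB1C2CCCC1CCC2 | intermediate
27 | 5-homofarnesyl-dihydropyranone | O=C1C[C@H]([C@@H]2CC(=O)NC2=O)OC=C1CC/C=C(\C)CC/C=C(\C)CCC=C(C)C | intermediate
28 | allylic alcohol (C4 mainly cis, not defined) | OC1C[C@H]([C@@H]2CC(=O)NC2=O)OC=C1CC/C=C(\C)CC/C=C(\C)CCC=C(C)C | intermediate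
29 | (3S)-3-[(2R,6S)-6-hydroxy-5-[(3E,7E)-4,8,12-trimethyltrideca-3,7,11-trien-1-yl]-3,6-dihydro-2H-pyran-2-yl]pyrrolidine-2,5-dione | CC(C)=CCC/C(C)=C/CC/C(C)=C/CCC1=CC[C@H]([C@@H]2CC(=O)NC2=O)O[C@@H]1O | target

## Totals and risks
Total steps: 22. Longest linear sequence: 19 (steps 1–16, then 20–22).

Steps most likely to fail:
1. **Step 9 (lactone-amide to hydroxy-imide transfer).** The conversion may be incomplete, or the product may revert to the lactone-amide after neutralisation.
   - Fallback: abandon the acyl transfer. Hydrolyse lactone acid 10 with LiOH and persilylate, then cleave the silyl esters to give the O-TBS diacid.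
   - Close the diacid to the cyclic succinic anhydride and convert it to 13 through the amic acid (NH3, then CDI or HMDS/ZnCl2).
2. **Step 20 (B-alkyl Suzuki on the N–H imide iodo-enone).** Protodeiodination or base-induced retro-oxa-Michael opening of the ring could compete.
   - Fallback: introduce the chain by olefination instead. Treat aldehyde 15 with a Still–Gennari phosphonoacetate α-alkylated with homofarnesyl iodide to give the Z-enoate.
   - HF then gives the 3-alkyl-5,6-dihydropyran-2-one, and N-deprotonation followed by DIBAL at −78 °C gives the lactol.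
3. **Step 22 (acidic transposition).** Material may leak to the ring-opened E-enal, or the lactol epimer ratio may be unfavourable.
   - Fallback: approach the lactol from the higher oxidation state. Oxidise the crude lactol (MnO2) to the robust δ-lactone and purify it.
   - Reduce the imide-anion form with DIBAL and work up at neutral pH, so that no acid touches the Z-enal/lactol system. The epimers are then separated and recycled as in step 22.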